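All runs are calculated on assumed constants; the scatter is artificial.

At early times a run shows its pace directly: the complex swaps one of its ligands for an incoming one, and the readings of the green run show 13.0% of its complex lost within 8.00 min.

| flask | starting complex | incoming ligand | temperature | remark | time |
|---|---|---|---|---|---|
| green | 0.068 M | 0.059 M | 20 °C | run made earlier |  |
| blue | 0.068 M | 0.13 M | 31 °C | run made earlier |  |
| ochre | 0.068 M | 0.29 M | 20 °C | run made earlier |  |
| violet | 0.12 M | 0.0612 M | 31 °C | run made earlier |  |
| ash | 0.25 M | 0.0612 M | 25 °C |  | 3.0 h |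
| alder | 0.068 M | 0.250 M | 25 °C |  | 3.0 h |
| larch | 0.25 M | 0.250 M | 25 °C |  | 3.0 h |
| maple | 0.068 M | 0.0612 M | 25 °C |  | 3.0 h |

| run | time / min | complex with one exchanged / % | starting complex / % |
|---|---|---|---|
| green | 8.00 | 12 | 87 |
| green | 25.0 | 27 | 68 |
| green | 40.0 | 43 | 54 |
| green | 60.0 | 50 | 48 |
| green | 90.0 | 59 | 36 |
| blue | 20.0 | 69 | 24 |
| blue | 40.0 | 80 | 12 |
| blue | 50.0 | 82 | 5 |
| blue | 80.0 | 87 | 6 |
| blue | 90.0 | 89 | 3 |
| ochre | 8.00 | 35 | 48 |
| ochre | 25.0 | 65 | 9 |
| ochre | 40.0 | 73 | 3 |
| ochre | 60.0 | 77 | 3 |
| ochre | 90.0 | 74 | 3 |
| violet | 20.0 | 35 | 63 |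
| violet | 40.0 | 45 | 55 |
| violet | 50.0 | 48 | 54 |
| violet | 80.0 | 46 | 51 |
| violet | 90.0 | 48 | 52 |

(standard deviation of a reading: 1.5 percentage points)

* ranking by amount of complex with one exchanged, in percent of the starting complex charged, from high to low, at 3.0 h (ash / alder / larch / maple)
* the amount of complex with one exchanged, in percent of the starting complex charged of the flask you put first, at 3.0 h
* the amount of complex with one exchanged, in percent of the starting complex charged of the flask you put last, at 3.0 h



Ask which numbers you need well for ash, the flask with the most complex against its ligand. Take the rate first. Reckoned from that early loss in green, with 0.059 M of ligand, an incoming ligand in ash, facing 0.25 M of complex, has a time constant of about 13.6 min. That is at the green temperature, and ash is warmer. Complex stands in excess there, a pseudo-first-order case, so 3.0 h holds about 13.3 time constants. Were the rate so far off that the count fell to 6.65, free ligand in ash would still come down to 0.131% of its charge, leaving the way back aside, so for ash you need not know the rate well.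

The way back comes next. Violet, with ligand charge over complex charge at 51.0%, reads 48% at 90.0 min, a gap of 3 percentage points against a scatter of 1.5 points, and I allow ash no wider a gap.

The charges matter directly, since each exchange spends one ligand. So the number to carry is the ligand ceiling, the incoming ligand charged divided by the starting complex charged, which for ash is 24.5%, with ligand as limiting reagent. Ligands per complex are 0.900 in maple, 1.00 in larch and 3.68 in alder. Ochre, at 4.26, has 23.0% of its complex missing from its last readings. So I put larch first, then alder, then maple, and ash last, just under its ceiling.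

The forecast differs on first place: alder > larch > maple > ash, with alder at 78%, “conversion complete, about 20% lost onward”, and ash at 23.7%.

The flasks give larch > alder > maple > ash, with larch at 83.8% and ash at 24.2%.

starting complex + incoming ligand ⇌ leaving ligand + complex with one exchanged (K = 38.0, k = 32.0 M⁻¹ h⁻¹, Ea = 48.0 kJ mol⁻¹, ΔH = −19.0 kJ mol⁻¹); complex with one exchanged + incoming ligand ⇌ leaving ligand + complex with two exchanged (K = 0.120, k = 170 M⁻¹ h⁻¹, Ea = 62.0 kJ mol⁻¹, ΔH = −13.0 kJ mol⁻¹); (constants at 25 °C) At 3.00 h, alder holds 19.9% as complex with two exchanged and larch 1.52%. Ash ends 0.30 points under its ceiling of 24.5%. With 0.62 M of starting complex in place of the charge of ash, all else as in ash, the ceiling scales to 9.88%, and that flask gives 9.84%.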